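**Retrosynthetic overview**
- Feature: on the imidazole ring, C4 and C5 each carry a CH2 group bonded to the para carbon of an oxygenated benzene ring. N1–H/N3 tautomerism exchanges C4 and C5, so the two arms differ only in OCH3 versus OSO3H, and the symmetric 4,5-bis(4-hydroxybenzyl)imidazole is a masked form of the target.
- Disconnections, backwards: the aryl O–S bond of the sulfate; one aryl O–CH3 bond; then both CH2–C(aryl) bonds at once, to 4,5-bis(hydroxymethyl)imidazole and two molecules of phenol (two-fold Friedel–Crafts alkylation through azafulvenium ions).
- The diol comes from imidazole-4,5-dicarboxylic acid by esterification and hydride reduction.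
- Ring formation: none; the imidazole ring and both benzene rings are bought intact.

Key step: step 3

Remark: the target is drawn neutral but should be handled as its inner salt (imidazolium aryl sulfate). The N–H tautomers of each 4,5-disubstituted imidazole are one compound. The azafulvenium ions 5 and 7 are drawn as monocations although they may carry a further N-proton in CH3SO3H.

**Route**

Step 1
Reactants: 1 imidazole-4,5-dicarboxylic acid
Product: 2 dimethyl 1H-imidazole-4,5-dicarboxylate
Conditions: MeOH, conc. H2SO4 (catalyst, in excess over the basic ring), reflux; neutral work-up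
Reagents that add atoms: methanol, CO
Why: Fischer esterification of both acid groups, driven by methanol as solvent; the protonated imidazole ring is inert to the conditions.

Step 2
Reactants: 2 dimethyl 1H-imidazole-4,5-dicarboxylate
Product: 3 4,5-bis(hydroxymethyl)-1H-imidazole
Conditions: LiAlH4 (4 equiv), THF, 0 °C to reflux; then Na2SO4·10H2O, salts leached with hot EtOH
Reagents that add atoms: none
Why: LiAlH4 reduction of both ester groups to primary alcohols after the N–H has consumed one hydride; the aromatic ring is not reduced, and the water-soluble diol is recovered from the aluminium salts by hot ethanol.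

Step 3
Reactants: 3 4,5-bis(hydroxymethyl)-1H-imidazole; 4 phenol
Product: 8 4,5-bis(4-hydroxybenzyl)-1H-imidazole, via first azafulvenium ion 5 (not isolated), via monobenzylated alcohol 6 (not isolated), via second azafulvenium ion 7 (not isolated)
Conditions: CH3SO3H (3 equiv), molten 4 (15 equiv), 110 °C
Reagents that add atoms: phenol (second molecule of 4, one per benzyl arm), Oc1ccccc1
Why: In the hot acid a CH2–OH2+ group loses water with electron release from the ring (N1 lone pair through C5=C4) to give azafulvenium ion 5, which the para carbon of a first molecule of phenol attacks in a Friedel–Crafts alkylation (electrophilic aromatic substitution) to give 6, and the second arm repeats the sequence through 7 with a second molecule of phenol. The closest known reaction type is the acid-promoted imidazolylmethylation of phenols and thiols by 4-(hydroxymethyl)imidazole salts, here run twice on one ring. No ring closes and no stereocenter is formed. The step needs para over ortho attack on phenol, capture of 7 by external phenol in preference to the neighbouring aryl ring, and one alkylation per phenol; the bulk of the delocalised cation, the poorly activated position meta to OH in the first aryl ring and the large excess of molten phenol should secure these. The protonated imidazole core is not nucleophilic, so the diol should not condense with itself irreversibly, and the basic product is parted from phenol by acid–base extraction.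

Step 4
Reactants: 8 4,5-bis(4-hydroxybenzyl)-1H-imidazole
Product: 9 4-(4-hydroxybenzyl)-5-(4-methoxybenzyl)-1H-imidazole
Conditions: Me3SiCHN2 (1.0 equiv, slow addition), iPr2NEt, MeOH–MeCN, rt; recovered 8 recycled
Reagents that add atoms: (trimethylsilyl)diazomethane, C[Si](C)(C)C=[N+]=[N-]
Why: O-methylation of a phenol with (trimethylsilyl)diazomethane in methanol is known chemistry in which diazomethane set free by methanolysis is protonated only by the phenolic O–H (pKa about 10), so the far less acidic imidazole N–H should stay unmethylated, while the choice between the two equivalent phenols is statistical and is handled by one equivalent of reagent and recycling of 8.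

Step 5
Reactants: 9 4-(4-hydroxybenzyl)-5-(4-methoxybenzyl)-1H-imidazole
Product: 10 Melanocin F, 4-{[5-(4-methoxybenzyl)-1H-imidazol-4-yl]methyl}phenyl hydrogen sulfate
Conditions: SO3·pyridine (3 equiv), pyridine, rt to 40 °C; then H2O, evaporation, C18 chromatography
Reagents that add atoms: sulfur trioxide–pyridine complex, [O-]S(=O)(=O)[n+]1ccccc1
Why: Sulfation of a phenol with a sulfur trioxide–amine complex is standard, and the imidazole nitrogen (conjugate acid pKa about 8) is more basic than pyridine, so the inner salt should remain on evaporation without any strong acid that could hydrolyse the sulfate ester.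

**Compound list**
1 | imidazole-4,5-dicarboxylic acid | OC(=O)c1nc[nH]c1C(=O)O | starting material
2 | dimethyl 1H-imidazole-4,5-dicarboxylate | COC(=O)c1nc[nH]c1C(=O)OC | intermediate
3 | 4,5-bis(hydroxymethyl)-1H-imidazole | OCc1nc[nH]c1CO | intermediate
4 | phenol | Oc1ccccc1 | starting material
5 | first azafulvenium ion, 5-(hydroxymethyl)-4-methylidene-4H-imidazol-1-ium (not isolated) | C=C1N=C[NH+]=C1CO | intermediate
6 | monobenzylated alcohol, 4-{[5-(hydroxymethyl)-1H-imidazol-4-yl]methyl}phenol (not isolated) | OCc1[nH]cnc1Cc1ccc(O)cc1 | intermediate
7 | second azafulvenium ion, 5-(4-hydroxybenzyl)-4-methylidene-4H-imidazol-1-ium (not isolated) | C=C1N=C[NH+]=C1Cc1ccc(O)cc1 | intermediate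
8 | 4,5-bis(4-hydroxybenzyl)-1H-imidazole | Oc1ccc(Cc2[nH]cnc2Cc2ccc(O)cc2)cc1 | intermediate
9 | 4-(4-hydroxybenzyl)-5-(4-methoxybenzyl)-1H-imidazole | COc1ccc(Cc2[nH]cnc2Cc2ccc(O)cc2)cc1 | intermediate
10 | Melanocin F, 4-{[5-(4-methoxybenzyl)-1H-imidazol-4-yl]methyl}phenyl hydrogen sulfate | COc1ccc(Cc2[nH]cnc2Cc2ccc(OS(=O)(=O)O)cc2)cc1 | target

**Step count**
Total steps: 5. Longest linear sequence: 5 steps (1 to 10).

**Steps most likely to fail**

1. Step 3. The double arylation may be spoiled by ortho attack on phenol, by a second alkylation of an already benzylated phenol ring, or by six-membered ring closure of the second cation onto the first aryl ring. The fallback makes the two CH2–aryl bonds by carbonyl addition and sets out from diol 3. Oxidation with activated MnO2 in hot dioxane should give 1H-imidazole-4,5-dicarbaldehyde F1. Addition of excess 4-(benzyloxy)phenylmagnesium bromide in THF (the first equivalent is spent on the N–H) should give the bis-carbinol (1H-imidazole-4,5-diyl)bis[(4-benzyloxyphenyl)methanol] F2, a mixture of diastereomers that need not be separated. Hydrogenolysis over Pd/C under H2 in AcOH with aqueous HCl should remove both benzylic hydroxyl groups and both O-benzyl groups at once, and the fallback comes back to the route at bis-phenol 8.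

2. Step 4. Methylation may reach the ring nitrogen, or run on to the bis-ether faster than recycling can make up for. The fallback blocks the ring nitrogen first and sets out from 8. TrCl and Et3N in DMF should tritylate the imidazole nitrogen selectively to give 4,5-bis(4-hydroxybenzyl)-1-trityl-1H-imidazole F3. One equivalent of MeI with K2CO3 in acetone should then alkylate a phenoxide, still statistically, to give the two regioisomeric mono-ethers 5-(4-hydroxybenzyl)-4-(4-methoxybenzyl)-1-trityl-1H-imidazole F4 and 4-(4-hydroxybenzyl)-5-(4-methoxybenzyl)-1-trityl-1H-imidazole F5, which are taken on together. Warm 80% aqueous AcOH should remove the trityl group from both, and they converge on 9.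

3. Step 5. Reagent may be consumed at the imidazole nitrogen, and the sulfate ester may be lost by hydrolysis during isolation of the inner salt. The fallback is an enzymatic sulfo transfer and sets out from 9. Aryl sulfotransferase from Desulfitobacterium hafniense with p-nitrophenyl sulfate as donor in buffer of pH about 9 at 30 °C should sulfate the phenol selectively under conditions that never become acidic. It arrives directly at 10, and no new compound arises on the way (F0).

Further compounds
F1 | step 3 | 1H-imidazole-4,5-dicarbaldehyde | O=Cc1nc[nH]c1C=O
F2 | step 3 | (1H-imidazole-4,5-diyl)bis[(4-benzyloxyphenyl)methanol], mixture of diastereomers | OC(c1ccc(OCc2ccccc2)cc1)c1nc[nH]c1C(O)c1ccc(OCc2ccccc2)cc1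
F3 | step 4 | 4,5-bis(4-hydroxybenzyl)-1-trityl-1H-imidazole | Oc1ccc(Cc2ncn(C(c3ccccc3)(c3ccccc3)c3ccccc3)c2Cc2ccc(O)cc2)cc1
F4 | step 4 | 5-(4-hydroxybenzyl)-4-(4-methoxybenzyl)-1-trityl-1H-imidazole | COc1ccc(Cc2ncn(C(c3ccccc3)(c3ccccc3)c3ccccc3)c2Cc2ccc(O)cc2)cc1
F5 | step 4 | 4-(4-hydroxybenzyl)-5-(4-methoxybenzyl)-1-trityl-1H-imidazole | Oc1ccc(Cc2ncn(C(c3ccccc3)(c3ccccc3)c3ccccc3)c2Cc2ccc(OC)cc2)cc1
F0 | step 5 | none | none
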